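**Retrosynthetic overview** (chain numbering: CO2H = C1, dioxane carbons C3–C6, enone C11–C13)

1. The (E)-enone comes last, by Wittig reaction on the C11 aldehyde (carried as a dimethyl acetal). The 1,2-dioxane is closed just before, by a C6 peroxide opening a β-lactone at C3 with inversion, which also releases the CO2H.
2. The C6–O bond comes from Co(acac)2/O2/Et3SiH peroxidation of a C6 alkene. The C5–C6 bond comes from B-alkyl Suzuki coupling of a C6–C11 enol triflate with the 9-BBN adduct of an alkenyl β-lactone (C3 by ketene–aldehyde [2+2], C4 by lactone-directed hydroboration).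
3. The C6–C11 keto acetal (C8, C10) comes from ozonolysis of (3S,5S)-1,3-diethyl-5-methylcyclohexene, made by trans-selective CuBr·SMe2-catalysed EtMgBr addition to (S)-5-methylcyclohex-2-enone.
4. The (S)-enone comes from the key step: enantioselective mono-hydrolysis (desymmetrisation) of the mirror-symmetric bis(enol ether) obtained by Birch reduction of 3,5-dimethoxytoluene.
5. Ring order: arene-derived carbocycle first (then cut open), β-lactone second, 1,2-dioxane last.

Assumption: the sense of induction of the chiral acid (step 2) and of the silylated cinchona alkaloid (step 8) is not known in advance, so the catalyst enantiomer (or pseudo-enantiomer) that gives the drawn products is used; alkene-isomer mixtures are drawn as their major isomer; the peroxidation at C6 is not stereoselective, so 18 and 19 are mixtures of both C6 epimers and are written without a descriptor at that carbon.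

**Step 1**
Reactants: 1 3,5-dimethoxytoluene
Product: 2 1,5-dimethoxy-3-methylcyclohexa-1,4-diene
Conditions: Li, NH3 (l), t-BuOH, THF, −78 to −33 °C; NH4Cl
Reagents that add atoms: none
Why: Birch reduction places the two new hydrogens on the carbon between the methoxy carbons and on the methyl-bearing carbon, which breaks the aromaticity and leaves a mirror-symmetric bis(enol ether) whose CH(CH3) carbon is prochiral.

**Step 2**
Reactants: 2 1,5-dimethoxy-3-methylcyclohexa-1,4-diene
Product: 4 (R)-3-methoxy-5-methylcyclohex-2-en-1-one, via unconjugated keto enol ether 3 (not isolated)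
Conditions: chiral N-triflylphosphoramide of 3,3'-bis(2,4,6-triisopropylphenyl)-BINOL (5 mol%), H2O (1.05 equiv), toluene, −40 °C; then Et3N (10 mol%), 0 °C
Reagents that add atoms: water, O
Why: Proposed new method: the confined chiral Brønsted acid C-protonates only one of the two enantiotopic enol ether double bonds, water traps the oxocarbenium/chiral anion pair and methanol is lost, so the methyl-bearing carbon becomes the future C8 stereocentre, while conjugation turns the second enol ether into an unreactive vinylogous ester and stops over-hydrolysis; the closest known reactions are chiral phosphoric acid catalysed enantioselective protonations of silyl enol ethers and desymmetrisations of prochiral cyclohexa-1,4-dienes.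

**Step 3**
Reactants: 4 (R)-3-methoxy-5-methylcyclohex-2-en-1-one
Product: 6 (S)-5-methylcyclohex-2-en-1-one, via allylic alcohol 5 (not isolated)
Conditions: i-Bu2AlH, CH2Cl2, −78 °C; then 1 M HCl, THF, 0 °C
Reagents that add atoms: water, O
Why: 1,2-reduction of the vinylogous ester followed by acid hydrolysis of the enol ether with loss of water (reductive 1,3-carbonyl transposition of a 3-alkoxyenone) gives the enone without touching the methyl stereocentre.

**Step 4**
Reactants: 6 (S)-5-methylcyclohex-2-en-1-one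
Product: 8 (3S,5S)-3-ethyl-5-methylcyclohex-1-en-1-yl trifluoromethanesulfonate, via magnesium enolate 7 (not isolated)
Conditions: EtMgBr, CuBr·SMe2 (5 mol%), THF, −78 °C; then N-(5-chloropyridin-2-yl)triflimide, −78 to 0 °C; NH4Cl
Reagents that add atoms: ethylmagnesium bromide, CC[Mg]Br; N-(5-chloropyridin-2-yl)-1,1,1-trifluoro-N-(trifluoromethanesulfonyl)methanesulfonamide (Comins' reagent), FC(F)(F)S(=O)(=O)N(c1ccc(Cl)cn1)S(=O)(=O)C(F)(F)F
Why: CuBr·SMe2-catalysed conjugate addition delivers ethyl axially, anti to the C5 methyl group (trans-3,5 product, which sets C10), and the regiodefined enolate is trapped on oxygen as the enol triflate.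

**Step 5**
Reactants: 8 (3S,5S)-3-ethyl-5-methylcyclohex-1-en-1-yl trifluoromethanesulfonate
Product: 9 (3S,5S)-1,3-diethyl-5-methylcyclohex-1-ene
Conditions: EtMgBr, Fe(acac)3 (5 mol%), THF/NMP, −30 °C
Reagents that add atoms: ethylmagnesium bromide, CC[Mg]Br
Why: Fe(acac)3-catalysed Kumada-type cross-coupling of an enol triflate with an alkyl Grignard reagent replaces OTf by ethyl without moving the double bond or touching the two stereocentres.

**Step 6**
Reactants: 9 (3S,5S)-1,3-diethyl-5-methylcyclohex-1-ene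
Product: 11 (5S,7S)-7-ethyl-8,8-dimethoxy-5-methyloctan-3-one, via methoxy hydroperoxide 10 (not isolated)
Conditions: O3, CH2Cl2/MeOH, −78 °C; TsOH·H2O (cat.), rt; NaHCO3, Me2S
Reagents that add atoms: ozone, [O-][O+]=O; methanol, CO
Why: ozonolysis with end-differentiating work-up: the carbonyl oxide forms on the more substituted carbon and is trapped by methanol as the methoxy hydroperoxide that Me2S reduces to the ethyl ketone, while the aldehyde end is acetalised, so the ring is opened to the C6–C11 chain with C8 and C10 intact.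

**Step 7**
Reactants: 11 (5S,7S)-7-ethyl-8,8-dimethoxy-5-methyloctan-3-one
Product: 13 (2Z,5S,7S)-7-ethyl-8,8-dimethoxy-5-methyloct-2-en-3-yl trifluoromethanesulfonate, via potassium enolate 12 (not isolated)
Conditions: KN(SiMe3)2, THF, −78 °C; N-(5-chloropyridin-2-yl)triflimide, −78 to −20 °C; NH4Cl
Reagents that add atoms: N-(5-chloropyridin-2-yl)-1,1,1-trifluoro-N-(trifluoromethanesulfonyl)methanesulfonamide (Comins' reagent), FC(F)(F)S(=O)(=O)N(c1ccc(Cl)cn1)S(=O)(=O)C(F)(F)F
Why: kinetic enolisation and O-triflation give the enol triflate (mainly the 2Z-2-ene shown, with minor double-bond isomers carried along because every isomer later gives the same C6 radical), and no stereocentre is touched.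

**Step 8**
Reactants: 14 2-ethylacrolein
Product: 15 (R)-4-(but-1-en-2-yl)oxetan-2-one
Conditions: AcCl, i-Pr2NEt, O-trimethylsilylquinine (10 mol%), LiClO4, Et2O/CH2Cl2, −78 °C
Reagents that add atoms: acetyl chloride, CC(=O)Cl
Why: alkaloid/LiClO4-catalysed ketene–aldehyde [2+2] cycloaddition (acyl halide–aldehyde cyclocondensation) adds the chiral ammonium enolate of ketene to one aldehyde face and sets the lactone carbinol carbon (future C3, made with the configuration that step 11 inverts).

**Step 9**
Reactants: 15 (R)-4-(but-1-en-2-yl)oxetan-2-one; 13 (2Z,5S,7S)-7-ethyl-8,8-dimethoxy-5-methyloct-2-en-3-yl trifluoromethanesulfonate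
Product: 17 (4R)-4-[(3S,5Z,7S,9S)-9-ethyl-5-ethylidene-10,10-dimethoxy-7-methyldecan-3-yl]oxetan-2-one, via alkylborane 16 (not isolated)
Conditions: 9-BBN, THF, 0 °C to rt; then 13, Pd(dppf)Cl2 (5 mol%), AsPh3, K3PO4·H2O, DMF, rt
Reagents that add atoms: none
Why: 9-BBN attacks the 1,1-disubstituted alkene in the conformer with the allylic hydrogen in the alkene plane, on the face anti to the ring CH2 of the lactone (substrate-directed hydroboration of an allylic C–O stereocentre, anti product, which sets C4), and the primary alkylborane is joined to the enol triflate by B-alkyl Suzuki–Miyaura coupling (C5–C6 bond).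

**Step 10**
Reactants: 17 (4R)-4-[(3S,5Z,7S,9S)-9-ethyl-5-ethylidene-10,10-dimethoxy-7-methyldecan-3-yl]oxetan-2-one
Product: 18 (4R)-4-[(3S,5RS,7S,9S)-5,9-diethyl-10,10-dimethoxy-7-methyl-5-(triethylsilylperoxy)decan-3-yl]oxetan-2-one (both epimers at decane C5 = chain C6)
Conditions: Co(acac)2 (10 mol%), O2 (1 atm), Et3SiH, ClCH2CH2Cl, rt
Reagents that add atoms: dioxygen, O=O; triethylsilane, CC[SiH](CC)CC
Why: Mukaiyama–Isayama hydroperoxysilylation (hydrogen-atom transfer to the alkene under Co(acac)2 catalysis, O2 trapping of the tertiary C6 radical, silylation) installs the tertiary peroxide from every alkene isomer present, but the planar radical is attacked on both faces without control, so 18 is an about 1:1 mixture of C6 epimers and half of the material is given up when C6 is fixed by the separation in step 11.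

**Step 11**
Reactants: 18 (4R)-4-[(3S,5RS,7S,9S)-5,9-diethyl-10,10-dimethoxy-7-methyl-5-(triethylsilylperoxy)decan-3-yl]oxetan-2-one (both C6 epimers)
Product: 20 2-[(3S,4S,6R)-4,6-diethyl-6-[(2S,4S)-4-ethyl-5,5-dimethoxy-2-methylpentyl]-1,2-dioxan-3-yl]acetic acid, via tetrabutylammonium peroxide 19 (not isolated)
Conditions: Bu4NF (1.1 equiv), THF (0.01 M), −40 to 0 °C; aq. HCl to pH 3; chromatography
Reagents that add atoms: none
Why: Proposed new method: fluoride removes the silyl group and the tertiary peroxide anion opens the β-lactone by 6-exo-tet attack at the alkyl carbon C3 with carboxylate as leaving group, so the 1,2-dioxane and the free acetic acid arm form together with inversion at C3 (3,4-cis), acyl attack being disfavoured because it needs an eight-membered ring; the closest known reactions are inversion-type openings of oxetanes by hydroperoxides, alkylations of hydroperoxide anions by secondary sulfonates and alkyl–oxygen cleavage of β-lactones by soft nucleophiles, and because both epimers of 18 cyclise, the 6R acid 20 is separated by chromatography from its 6S ring epimer, which is discarded.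

**Step 12**
Reactants: 20 2-[(3S,4S,6R)-4,6-diethyl-6-[(2S,4S)-4-ethyl-5,5-dimethoxy-2-methylpentyl]-1,2-dioxan-3-yl]acetic acid
Product: 21 2-[(3S,4S,6R)-4,6-diethyl-6-[(2S,4S)-4-formyl-2-methylhexyl]-1,2-dioxan-3-yl]acetic acid
Conditions: 1 M HCl, THF, 0 °C, 1 h
Reagents that add atoms: water, O
Why: mild acid hydrolysis of the dimethyl acetal frees the aldehyde without harming the dialkyl peroxide, and the α-branched aldehyde is used at once so that C10 does not epimerise.

**Step 13**
Reactants: 21 2-[(3S,4S,6R)-4,6-diethyl-6-[(2S,4S)-4-formyl-2-methylhexyl]-1,2-dioxan-3-yl]acetic acid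
Product: 22 2-[(3S,4S,6R)-4,6-diethyl-6-[(2S,4S,5E)-4-ethyl-2-methyl-7-oxooct-5-en-1-yl]-1,2-dioxan-3-yl]acetic acid
Conditions: Ph3P=CHC(O)CH3 (2.5 equiv), CH2Cl2, rt
Reagents that add atoms: 1-(triphenyl-λ5-phosphanylidene)propan-2-one, CC(=O)C=P(c1ccccc1)(c1ccccc1)c1ccccc1
Why: Wittig olefination with the stabilised acetonylidene ylide gives the (E)-enone selectively and tolerates the peroxide and the free acid (the extra ylide buffers the carboxylic acid).

**Compound list**

1 | 3,5-dimethoxytoluene | COc1cc(C)cc(OC)c1 | starting material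
2 | 1,5-dimethoxy-3-methylcyclohexa-1,4-diene | COC1=CC(C)C=C(OC)C1 | intermediate
3 | (S)-3-methoxy-5-methylcyclohex-3-en-1-one (unconjugated keto enol ether; not isolated) | O=C1C[C@H](C)C=C(OC)C1 | intermediate
4 | (R)-3-methoxy-5-methylcyclohex-2-en-1-one | COC1=CC(=O)C[C@H](C)C1 | intermediate
5 | (5S)-3-methoxy-5-methylcyclohex-2-en-1-ol (both C1 epimers; not isolated) | COC1=CC(O)C[C@H](C)C1 | intermediate
6 | (S)-5-methylcyclohex-2-en-1-one | O=C1C=CC[C@H](C)C1 | intermediate
7 | bromomagnesium (3S,5S)-3-ethyl-5-methylcyclohex-1-en-1-olate (not isolated) | CC[C@@H]1C=C(O[Mg]Br)C[C@@H](C)C1 | intermediate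
8 | (3S,5S)-3-ethyl-5-methylcyclohex-1-en-1-yl trifluoromethanesulfonate | CC[C@@H]1C=C(OS(=O)(=O)C(F)(F)F)C[C@@H](C)C1 | intermediate
9 | (3S,5S)-1,3-diethyl-5-methylcyclohex-1-ene | CC[C@@H]1C=C(CC)C[C@@H](C)C1 | intermediate
10 | (5S,7S)-7-ethyl-3-hydroperoxy-3,8,8-trimethoxy-5-methyloctane (both C3 epimers; not isolated) | CCC(OC)(OO)C[C@@H](C)C[C@H](CC)C(OC)OC | intermediate
11 | (5S,7S)-7-ethyl-8,8-dimethoxy-5-methyloctan-3-one | CCC(=O)C[C@@H](C)C[C@H](CC)C(OC)OC | intermediate
12 | potassium (2Z,5S,7S)-7-ethyl-8,8-dimethoxy-5-methyloct-2-en-3-olate (not isolated) | C/C=C(\[O-])C[C@@H](C)C[C@H](CC)C(OC)OC.[K+] | intermediate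
13 | (2Z,5S,7S)-7-ethyl-8,8-dimethoxy-5-methyloct-2-en-3-yl trifluoromethanesulfonate (major isomer; minor double-bond isomers carried along) | C/C=C(\OS(=O)(=O)C(F)(F)F)C[C@@H](C)C[C@H](CC)C(OC)OC | intermediate
14 | 2-ethylacrolein (2-methylidenebutanal) | CCC(=C)C=O | starting material
15 | (R)-4-(but-1-en-2-yl)oxetan-2-one | C=C(CC)[C@H]1CC(=O)O1 | intermediate
16 | 9-[(2R)-2-[(2R)-4-oxooxetan-2-yl]butyl]-9-borabicyclo[3.3.1]nonane (not isolated) | CC[C@@H](CB1C2CCCC1CCC2)[C@H]1CC(=O)O1 | intermediate
17 | (4R)-4-[(3S,5Z,7S,9S)-9-ethyl-5-ethylidene-10,10-dimethoxy-7-methyldecan-3-yl]oxetan-2-one (major alkene isomer) | C/C=C(\C[C@H](CC)[C@H]1CC(=O)O1)C[C@@H](C)C[C@H](CC)C(OC)OC | intermediate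
18 | (4R)-4-[(3S,5RS,7S,9S)-5,9-diethyl-10,10-dimethoxy-7-methyl-5-(triethylsilylperoxy)decan-3-yl]oxetan-2-one (both C6 epimers, about 1:1; the 5R epimer leads to the target) | CCC(C[C@H](CC)[C@H]1CC(=O)O1)(OO[Si](CC)(CC)CC)C[C@@H](C)C[C@H](CC)C(OC)OC | intermediate
19 | tetrabutylammonium (3S,5RS,7S,9S)-5,9-diethyl-10,10-dimethoxy-7-methyl-3-[(2R)-4-oxooxetan-2-yl]decane-5-peroxolate (both C6 epimers; not isolated) | CCC(C[C@H](CC)[C@H]1CC(=O)O1)(O[O-])C[C@@H](C)C[C@H](CC)C(OC)OC.CCCC[N+](CCCC)(CCCC)CCCC | intermediate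
20 | 2-[(3S,4S,6R)-4,6-diethyl-6-[(2S,4S)-4-ethyl-5,5-dimethoxy-2-methylpentyl]-1,2-dioxan-3-yl]acetic acid (single 6R epimer after chromatography) | CC[C@H](C(OC)OC)C[C@H](C)C[C@]1(CC)C[C@H](CC)[C@H](CC(=O)O)OO1 | intermediate
21 | 2-[(3S,4S,6R)-4,6-diethyl-6-[(2S,4S)-4-formyl-2-methylhexyl]-1,2-dioxan-3-yl]acetic acid | CC[C@H](C=O)C[C@H](C)C[C@]1(CC)C[C@H](CC)[C@H](CC(=O)O)OO1 | intermediate
22 | 2-[(3S,4S,6R)-4,6-diethyl-6-[(2S,4S,5E)-4-ethyl-2-methyl-7-oxooct-5-en-1-yl]-1,2-dioxan-3-yl]acetic acid | CC[C@H](/C=C/C(C)=O)C[C@H](C)C[C@]1(CC)C[C@H](CC)[C@H](CC(=O)O)OO1 | target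

**Step count and risks**

Total: 13 steps. Longest linear sequence: 12 steps (steps 1–7 and 9–13); step 8 is a one-step branch.

The three steps most likely to fail are steps 2, 9 and 11.

Step 2 is a new desymmetrising protonation. Its enantioselectivity is untested, and the methanol released could erode it by acid-catalysed exchange of the vinylogous ester. The fallback sets out from 2 and comes back at 8, replacing the desymmetrisation by a catalytic kinetic resolution. Aqueous oxalic acid hydrolyses 2 to racemic 3-methoxy-5-methylcyclohex-2-en-1-one F1. Reduction with i-Bu2AlH followed by HCl gives racemic 5-methylcyclohex-2-en-1-one F2. Cu(OTf)2 (1 mol%), a chiral BINOL-derived phosphoramidite (2 mol%) and Et2Zn (0.55 equiv) in toluene at −40 °C then consume only the (S)-enone in a trans-selective conjugate addition, which gives ethylzinc (3S,5S)-3-ethyl-5-methylcyclohex-1-en-1-olate F3. This enolate is triflated in the same flask with Comins' reagent to give 8 directly, and the unreacted (R)-enone is separated.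

Step 9 carries three risks: the diastereoselectivity of the lactone-directed hydroboration (C4), survival of the β-lactone under the basic coupling, and 1,3-elimination of the borate onto the lactone C–O bond. The fallback sets out from 13 and comes back at 17. It takes C4 from a preformed building block and builds the lactone last, so the separate lactone synthesis of step 8 is not needed. Methyl (S)-2-(hydroxymethyl)butanoate (the ethyl homologue of the Roche ester) is converted with I2/PPh3/imidazole into methyl (R)-2-(iodomethyl)butanoate F4. Insertion of Zn dust in DMF gives [(2R)-2-(methoxycarbonyl)butyl]zinc iodide F5. Negishi coupling with 13 (Pd(OAc)2, SPhos, THF) gives methyl (2S,4Z,6S,8S)-2,8-diethyl-4-ethylidene-9,9-dimethoxy-6-methylnonanoate F6. Reduction with i-Bu2AlH at −78 °C gives (2S,4Z,6S,8S)-2,8-diethyl-4-ethylidene-9,9-dimethoxy-6-methylnonanal F7. The ketene–aldehyde cycloaddition of step 8 (AcCl, i-Pr2NEt, silylated cinchona alkaloid, LiClO4), now under catalyst control on a saturated α-branched aldehyde, converts F7 into 17.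

Step 11 is a new ring closure; acyl attack on the lactone or base-induced decomposition could compete. The fallback sets out from 17 and comes back at 20. It replaces the lactone by a secondary mesylate that has no carbonyl group. LiBH4 reduces 17 to (3R,4S,6Z,8S,10S)-4,10-diethyl-6-ethylidene-11,11-dimethoxy-8-methylundecane-1,3-diol F8. TBSCl/imidazole protects the primary alcohol to give (3R,4S,6Z,8S,10S)-1-(tert-butyldimethylsilyloxy)-4,10-diethyl-6-ethylidene-11,11-dimethoxy-8-methylundecan-3-ol F9. MsCl/Et3N gives (3R,4S,6Z,8S,10S)-1-(tert-butyldimethylsilyloxy)-4,10-diethyl-6-ethylidene-11,11-dimethoxy-8-methylundecan-3-yl methanesulfonate F10. Co(acac)2/O2/Et3SiH gives (3R,4S,6RS,8S,10S)-1-(tert-butyldimethylsilyloxy)-4,6,10-triethyl-11,11-dimethoxy-8-methyl-6-(triethylsilylperoxy)undecan-3-yl methanesulfonate F11 as both C6 epimers. Bu4NF then removes both silyl groups, the freed peroxide displaces the mesylate with inversion, and chromatography gives 2-[(3S,4S,6R)-4,6-diethyl-6-[(2S,4S)-4-ethyl-5,5-dimethoxy-2-methylpentyl]-1,2-dioxan-3-yl]ethan-1-ol F12. TEMPO (cat.), NaOCl (cat.) and NaClO2 in MeCN/pH 6.7 phosphate buffer oxidise F12 to 20.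

**Further compounds**

F1 | step 2 | racemic 3-methoxy-5-methylcyclohex-2-en-1-one | COC1=CC(=O)CC(C)C1
F2 | step 2 | racemic 5-methylcyclohex-2-en-1-one | O=C1C=CCC(C)C1
F3 | step 2 | ethylzinc (3S,5S)-3-ethyl-5-methylcyclohex-1-en-1-olate | CC[C@@H]1C=C(O[Zn]CC)C[C@@H](C)C1
F4 | step 9 | methyl (R)-2-(iodomethyl)butanoate | CC[C@@H](CI)C(=O)OC
F5 | step 9 | [(2R)-2-(methoxycarbonyl)butyl]zinc iodide | CC[C@@H](C[Zn]I)C(=O)OC
F6 | step 9 | methyl (2S,4Z,6S,8S)-2,8-diethyl-4-ethylidene-9,9-dimethoxy-6-methylnonanoate | C/C=C(\C[C@H](CC)C(=O)OC)C[C@@H](C)C[C@H](CC)C(OC)OC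
F7 | step 9 | (2S,4Z,6S,8S)-2,8-diethyl-4-ethylidene-9,9-dimethoxy-6-methylnonanal | C/C=C(\C[C@H](CC)C=O)C[C@@H](C)C[C@H](CC)C(OC)OC
F8 | step 11 | (3R,4S,6Z,8S,10S)-4,10-diethyl-6-ethylidene-11,11-dimethoxy-8-methylundecane-1,3-diol | C/C=C(\C[C@H](CC)[C@H](O)CCO)C[C@@H](C)C[C@H](CC)C(OC)OC
F9 | step 11 | (3R,4S,6Z,8S,10S)-1-(tert-butyldimethylsilyloxy)-4,10-diethyl-6-ethylidene-11,11-dimethoxy-8-methylundecan-3-ol | C/C=C(\C[C@H](CC)[C@H](O)CCO[Si](C)(C)C(C)(C)C)C[C@@H](C)C[C@H](CC)C(OC)OC
F10 | step 11 | (3R,4S,6Z,8S,10S)-1-(tert-butyldimethylsilyloxy)-4,10-diethyl-6-ethylidene-11,11-dimethoxy-8-methylundecan-3-yl methanesulfonate | C/C=C(\C[C@H](CC)[C@H](OS(C)(=O)=O)CCO[Si](C)(C)C(C)(C)C)C[C@@H](C)C[C@H](CC)C(OC)OC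
F11 | step 11 | (3R,4S,6RS,8S,10S)-1-(tert-butyldimethylsilyloxy)-4,6,10-triethyl-11,11-dimethoxy-8-methyl-6-(triethylsilylperoxy)undecan-3-yl methanesulfonate (both C6 epimers) | CCC(C[C@H](CC)[C@H](OS(C)(=O)=O)CCO[Si](C)(C)C(C)(C)C)(OO[Si](CC)(CC)CC)C[C@@H](C)C[C@H](CC)C(OC)OC
F12 | step 11 | 2-[(3S,4S,6R)-4,6-diethyl-6-[(2S,4S)-4-ethyl-5,5-dimethoxy-2-methylpentyl]-1,2-dioxan-3-yl]ethan-1-ol | CC[C@H](C(OC)OC)C[C@H](C)C[C@]1(CC)C[C@H](CC)[C@H](CCO)OO1
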